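**Retrosynthetic overview**
1. The ester is made last: target ⇒ dienol 13 + an aryl–CO bond, formed from the alkoxycarbonylimidazole of 13 and a magnesiated guaiacol built from catechol, with no phenol protection.
2. 13 ⇒ racemic (2Z,6Z)-dienone 12: C1 and C10 are set together by asymmetric hydrogenation with dynamic kinetic resolution.
3. 12 ⇒ hydroazulene 1,3-diol monomesylate 11: Grob (Wharton) fragmentation of the ring-fusion bond expands the 5/7 bicycle to the ten-membered ring and fixes both Z alkenes.
4. 11 ⇒ cyclopentanone 5 + 4-methylpent-4-enal + vinyl: aldol (quaternary carbon and carbinol), vinyl addition, ring-closing metathesis.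
5. Ring order: cyclopentane (bought; isopropyl from acetone) → cycloheptene (metathesis) → cyclodecadiene (fragmentation).

Assumption: 4-methylpent-4-enal (CAS 3973-43-1) is bought as a catalogue aldehyde; compounds 3–12 are racemic, R*/S* give relative configuration, and their SMILES show one enantiomer.

**Route**

Step 1
Reactants: 1 2-methylcyclopentan-1-one; 2 acetone
Product: 3 2-(2-hydroxypropan-2-yl)-5-methylcyclopentan-1-one (racemic cis/trans mixture)
Conditions: LiN(i-Pr)2, THF, −78 °C; then 2, −78 °C; H2O
Reagents that add atoms: none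
Why: Kinetic lithium-enolate aldol addition, in which the amide base removes the less hindered C5–H of 1 and the enolate adds to acetone; the new ring stereocentre forms unselectively, which is harmless because it is reset later.

Step 2
Reactants: 3
Product: 5 2-methyl-5-(propan-2-yl)cyclopentan-1-one (racemic cis/trans mixture), via isopropylidene enone 4 (not isolated)
Conditions: TsOH·H2O (10 mol %), Pd/C (5 mol %), H2 (3 atm), EtOAc, 50 °C
Reagents that add atoms: none
Why: Acid-catalysed dehydration of the tertiary aldol to the conjugated enone 4 and heterogeneous hydrogenation of its C=C in the same flask (tandem dehydration–hydrogenation); the cis/trans ratio does not matter because C2 is enolised in step 3 and C5 is equilibrated in step 7.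

Step 3
Reactants: 5; 6 4-methylpent-4-enal
Product: 7 (2R*)-2-[(1R*)-1-hydroxy-4-methylpent-4-en-1-yl]-2-methyl-5-(propan-2-yl)cyclopentan-1-one (racemic; C5 epimers)
Conditions: LiN(i-Pr)2, THF, −78 °C, 45 min; then 6, −78 °C, 15 min; H2O at −78 °C
Reagents that add atoms: none
Why: Zimmerman–Traxler aldol addition of a tetrasubstituted lithium enolate, in which the base takes the methine H next to CH3 rather than the one shielded by isopropyl, and the chair transition state with the aldehyde chain equatorial gives the quaternary carbon and the carbinol in the (1′R*,2R*) relationship that later becomes the 6Z alkene.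

Step 4
Reactants: 7; 8 vinylmagnesium bromide
Product: 9 (2R*)-1-ethenyl-2-[(1R*)-1-hydroxy-4-methylpent-4-en-1-yl]-2-methyl-5-(propan-2-yl)cyclopentan-1-ol (racemic; C1 and C5 epimers)
Conditions: CeCl3 (3 equiv), 8 (3 equiv), THF, −78 → 0 °C; H2O
Reagents that add atoms: none
Why: Organocerium (Imamoto) 1,2-addition, which tolerates the hindered enolisable ketone and the free hydroxyl (as its alkoxide) without retro-aldol; the new tertiary carbinol centre forms as a mixture and is erased in step 6.

Step 5
Reactants: 9
Product: 10 (8R*,8aR*)-5,8a-dimethyl-3-(propan-2-yl)-1,2,3,3a,6,7,8,8a-octahydroazulene-3a,8-diol (racemic; C3 and C3a epimers)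
Conditions: second-generation Hoveyda–Grubbs catalyst (5 mol %), toluene (0.005 M), 80 °C
Reagents that add atoms: none
Why: Ring-closing metathesis of the vinyl carbinol with the 1,1-disubstituted alkene; the trisubstituted alkene is necessarily cis inside the seven-membered ring and becomes the 2Z alkene, and no stereocentre is formed.

Step 6
Reactants: 10
Product: 12 (2Z,6Z)-3,7-dimethyl-10-(propan-2-yl)cyclodeca-2,6-dien-1-one (racemic), via C8 mesylate 11 (not isolated)
Conditions: MsCl (1.1 equiv), Et3N (1.5 equiv), THF, −20 °C; then KOtBu (2.5 equiv), −78 → 0 °C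
Reagents that add atoms: none
Why: Grob (Wharton) fragmentation of a 1,3-diol monosulfonate, in which the secondary hydroxyl is mesylated selectively and the potassium alkoxide at C3a then expels mesylate through the anti-periplanar C3a–C8a bond; the concerted anti geometry turns the (8R*,8aR*) relationship into the 6Z alkene, and the three old stereocentres disappear.

Step 7
Reactants: 12
Product: 13 (1R,2Z,6Z,10S)-3,7-dimethyl-10-(propan-2-yl)cyclodeca-2,6-dien-1-ol
Conditions: trans-RuCl2[(R)-binap][(S,S)-dpen] (1 mol %), KOtBu (10 mol %), H2 (10 atm), i-PrOH, 30 °C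
Reagents that add atoms: none
Why: Proposed new method: asymmetric hydrogenation with dynamic kinetic resolution of a racemic α′-branched ten-membered Z-enone, in which KOtBu interconverts the enantiomers of 12 through the C1–C10 enolate while the divalent ruthenium hydride/NH catalyst delivers H–/H+ outer-sphere to C=O only (no C=C reduction) of the matched (10S)-ketone on the face that puts OH cis to isopropyl, so C1 (R) and C10 (S) are set together; the closest known reaction type is the BINAP/diamine–ruthenium (Noyori) hydrogenation of racemic 2-alkylcycloalkanones to cis-alcohols and of simple enones to allylic alcohols, and the catalyst antipode is chosen by analogy with 2-isopropylcyclohexanone, to be confirmed by Mosher analysis.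

Step 8
Reactants: 14 benzene-1,2-diol (catechol)
Product: 15 2-methoxyphenol
Conditions: MeI (1.0 equiv), Li2CO3, DMF, 55 °C
Reagents that add atoms: iodomethane CI
Why: Williamson mono-O-methylation of the catechol monophenolate with one equivalent of iodomethane and a weak base; 15 is separated from catechol and the dimethyl ether by extraction and distillation.

Step 9
Reactants: 15
Product: 16 4-iodo-2-methoxyphenol
Conditions: N-iodosuccinimide (1.0 equiv), CF3CO2H (10 mol %), MeCN, 0 °C
Reagents that add atoms: N-iodosuccinimide O=C1CCC(=O)N1I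
Why: Electrophilic aromatic iodination, directed para to the free hydroxyl as the stronger activating group.

Step 10
Reactants: 13; 16
Product: 19 (1R,2Z,6Z,10S)-3,7-dimethyl-10-(propan-2-yl)cyclodeca-2,6-dien-1-yl 4-hydroxy-3-methoxybenzoate, via dienyl imidazole-1-carboxylate 17 (not isolated), via magnesiated phenolate 18 (not isolated)
Conditions: 13, n-BuLi (1.0 equiv), THF, −78 °C, then 1,1′-carbonyldiimidazole (1.0 equiv), −78 → 0 °C; separately 16, MeMgCl (1.0 equiv), LiCl, THF, −20 °C, then i-PrMgCl (1.1 equiv), 25 °C; combine at −40 → 0 °C; H2O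
Reagents that add atoms: 1,1′-carbonyldiimidazole O=C(n1ccnc1)n1ccnc1
Why: Ester synthesis from a Grignard reagent and an alkyl imidazole-1-carboxylate, in which iodine–magnesium exchange on the magnesium phenolate of 16 gives aryl Grignard 18 and this displaces imidazolide at the carbonyl of 17; the C1–O bond is never broken, so C1 and C10 keep their configuration and the phenol is released on work-up.

**Compound list**
1 | 2-methylcyclopentan-1-one | CC1CCCC1=O | starting material
2 | acetone | CC(C)=O | starting material
3 | 2-(2-hydroxypropan-2-yl)-5-methylcyclopentan-1-one (racemic, cis/trans) | CC1CCC(C(C)(C)O)C1=O | intermediate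
4 | 2-methyl-5-(propan-2-ylidene)cyclopentan-1-one (racemic) | CC1CCC(=C(C)C)C1=O | intermediate
5 | 2-methyl-5-(propan-2-yl)cyclopentan-1-one (racemic, cis/trans) | CC1CCC(C(C)C)C1=O | intermediate
6 | 4-methylpent-4-enal | CC(=C)CCC=O | starting material
7 | (2R*)-2-[(1R*)-1-hydroxy-4-methylpent-4-en-1-yl]-2-methyl-5-(propan-2-yl)cyclopentan-1-one (racemic, C5 epimers) | CC(=C)CC[C@@H](O)[C@@]1(C)CCC(C(C)C)C1=O | intermediate
8 | vinylmagnesium bromide | C=C[Mg]Br | starting material
9 | (2R*)-1-ethenyl-2-[(1R*)-1-hydroxy-4-methylpent-4-en-1-yl]-2-methyl-5-(propan-2-yl)cyclopentan-1-ol (racemic, C1/C5 epimers) | CC(=C)CC[C@@H](O)[C@@]1(C)CCC(C(C)C)C1(O)C=C | intermediate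
10 | (8R*,8aR*)-5,8a-dimethyl-3-(propan-2-yl)-1,2,3,3a,6,7,8,8a-octahydroazulene-3a,8-diol (racemic, C3/C3a epimers; tertiary OH on fusion carbon C3a next to the C4=C5 alkene, secondary OH on C8 next to the angular-methyl carbon C8a) | CC1=CC2(O)C(C(C)C)CC[C@]2(C)[C@H](O)CC1 | intermediate
11 | (8R*,8aR*)-3a-hydroxy-5,8a-dimethyl-3-(propan-2-yl)-1,2,3,3a,6,7,8,8a-octahydroazulen-8-yl methanesulfonate (racemic) | CC1=CC2(O)C(C(C)C)CC[C@]2(C)[C@H](OS(C)(=O)=O)CC1 | intermediate
12 | (2Z,6Z)-3,7-dimethyl-10-(propan-2-yl)cyclodeca-2,6-dien-1-one (racemic) | O=C1/C=C(/C)CC/C=C(/C)CCC1C(C)C | intermediate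
13 | (1R,2Z,6Z,10S)-3,7-dimethyl-10-(propan-2-yl)cyclodeca-2,6-dien-1-ol | O[C@H]1/C=C(/C)CC/C=C(/C)CC[C@H]1C(C)C | intermediate
14 | benzene-1,2-diol (catechol) | Oc1ccccc1O | starting material
15 | 2-methoxyphenol | COc1ccccc1O | intermediate
16 | 4-iodo-2-methoxyphenol | COc1cc(I)ccc1O | intermediate
17 | (1R,2Z,6Z,10S)-3,7-dimethyl-10-(propan-2-yl)cyclodeca-2,6-dien-1-yl 1H-imidazole-1-carboxylate | O=C(O[C@H]1/C=C(/C)CC/C=C(/C)CC[C@H]1C(C)C)n1ccnc1 | intermediate
18 | chloromagnesium 4-(chloromagnesio)-2-methoxyphenolate | COc1cc([Mg]Cl)ccc1O[Mg]Cl | intermediate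
19 | (1R,2Z,6Z,10S)-3,7-dimethyl-10-(propan-2-yl)cyclodeca-2,6-dien-1-yl 4-hydroxy-3-methoxybenzoate | COc1cc(C(=O)O[C@H]2/C=C(/C)CC/C=C(/C)CC[C@H]2C(C)C)ccc1O | target

**Step count and risks**
Total step count: 10. Longest linear sequence: 8 steps (1–7, then 10).

Steps most likely to fail:

Step 7 (proposed new step). Racemisation of 12 may be slower than reduction, which would give only a kinetic resolution. The base may also deconjugate the enone, or the cis/trans or absolute sense may be wrong. The fallback uses known chemistry, sets out from 12 and comes back at 13. LiBH(s-Bu)3 in THF at −78 °C reduces racemic 12 at the carbonyl only (β,β-disubstituted enone) to the racemic cis-alcohol, that is 13 together with its enantiomer (1S,2Z,6Z,10R)-3,7-dimethyl-10-(propan-2-yl)cyclodeca-2,6-dien-1-ol F2; any trans isomer is removed on silica. Esterification with (S)-2-methoxy-2-phenylacetic acid (DCC, DMAP, CH2Cl2) gives two diastereomers, (1R,2Z,6Z,10S)-3,7-dimethyl-10-(propan-2-yl)cyclodeca-2,6-dien-1-yl (2S)-2-methoxy-2-phenylacetate F3 and (1S,2Z,6Z,10R)-3,7-dimethyl-10-(propan-2-yl)cyclodeca-2,6-dien-1-yl (2S)-2-methoxy-2-phenylacetate F4, which are separated by chromatography. Methanolysis of F3 (K2CO3, MeOH) returns 13.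

Step 3. The base may also deprotonate the isopropyl-bearing carbon, the syn/anti ratio may be modest, and the adduct can undergo retro-aldol. The fallback sets out from 3 and comes back at 7. Compound 3 is dehydrated without hydrogenation (TsOH, toluene, reflux) and enone 4 is isolated. LiN(i-Pr)2 at −78 °C can then remove only the α′-H on the methyl-bearing carbon, because the other α-carbon is sp2. The cross-conjugated enolate adds 6 to give (2R*)-2-[(1R*)-1-hydroxy-4-methylpent-4-en-1-yl]-2-methyl-5-(propan-2-ylidene)cyclopentan-1-one F1, which has only two stereocentres, so the diastereomers are easy to separate. Li in NH3/THF at −78 °C (dissolving-metal conjugate reduction; the isolated alkene is untouched) then gives 7.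

Step 10. Iodine–magnesium exchange on the electron-rich phenolate may be incomplete, and O-acylation or double addition may compete. The fallback sets out from 16 and comes back at 19. TBSCl and imidazole give tert-butyl(4-iodo-2-methoxyphenoxy)dimethylsilane F5. Exchange with i-PrMgCl·LiCl followed by CO2 gives 4-{[tert-butyl(dimethyl)silyl]oxy}-3-methoxybenzoic acid F6. Yamaguchi esterification with 13 (2,4,6-trichlorobenzoyl chloride, Et3N, then DMAP) gives (1R,2Z,6Z,10S)-3,7-dimethyl-10-(propan-2-yl)cyclodeca-2,6-dien-1-yl 4-{[tert-butyl(dimethyl)silyl]oxy}-3-methoxybenzoate F7. Bu4NF/AcOH in THF then gives 19.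

**Further compounds**
F1 | step 3 | (2R*)-2-[(1R*)-1-hydroxy-4-methylpent-4-en-1-yl]-2-methyl-5-(propan-2-ylidene)cyclopentan-1-one (racemic) | CC(=C)CC[C@@H](O)[C@@]1(C)CCC(=C(C)C)C1=O
F2 | step 7 | (1S,2Z,6Z,10R)-3,7-dimethyl-10-(propan-2-yl)cyclodeca-2,6-dien-1-ol | O[C@@H]1/C=C(/C)CC/C=C(/C)CC[C@@H]1C(C)C
F3 | step 7 | (1R,2Z,6Z,10S)-3,7-dimethyl-10-(propan-2-yl)cyclodeca-2,6-dien-1-yl (2S)-2-methoxy-2-phenylacetate | CO[C@H](C(=O)O[C@H]1/C=C(/C)CC/C=C(/C)CC[C@H]1C(C)C)c1ccccc1
F4 | step 7 | (1S,2Z,6Z,10R)-3,7-dimethyl-10-(propan-2-yl)cyclodeca-2,6-dien-1-yl (2S)-2-methoxy-2-phenylacetate | CO[C@H](C(=O)O[C@@H]1/C=C(/C)CC/C=C(/C)CC[C@@H]1C(C)C)c1ccccc1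
F5 | step 10 | tert-butyl(4-iodo-2-methoxyphenoxy)dimethylsilane | COc1cc(I)ccc1O[Si](C)(C)C(C)(C)C
F6 | step 10 | 4-{[tert-butyl(dimethyl)silyl]oxy}-3-methoxybenzoic acid | COc1cc(C(=O)O)ccc1O[Si](C)(C)C(C)(C)C
F7 | step 10 | (1R,2Z,6Z,10S)-3,7-dimethyl-10-(propan-2-yl)cyclodeca-2,6-dien-1-yl 4-{[tert-butyl(dimethyl)silyl]oxy}-3-methoxybenzoate | COc1cc(C(=O)O[C@H]2/C=C(/C)CC/C=C(/C)CC[C@H]2C(C)C)ccc1O[Si](C)(C)C(C)(C)C
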